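## Structural features

The target is a 3a,4,5,7a-tetrahydro-1H-indene. Cyclopentene ring B (C1, C2, C3, C3a, C7a; C2=C3, ethyl on C3, methyl on C1) is trans-fused through C3a–C7a to cyclohexene ring A (C3a, C4, C5, C6, C7, C7a; C6=C7, ethyl on C7). Five contiguous stereocentres run C1–C7a–C3a–C4–C5 (1S,7aR,3aS,4S,5R). The C1 methyl is trans to the C7a–C7 bond, and at the two adjacent quaternary carbons the carboxyl (C4) and the (E)-styryl group (C5) lie on the face of H-3a, with the C4 methyl and C5 ethyl on the other. The styrene and the two trisubstituted alkenes exclude hydrogenation, strong acid and electrophilic halogen late in the route. An ester on C4 would be very hard to cleave, so the acid is best formed free. The real difficulty is the C4–C5 bond, which joins two stereogenic, fully substituted carbons inside ring A.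

The key step uses the fact that the carboxyl sits on C4, C4 is bonded to C5, and C5 is allylic to C6=C7. This γ,δ-unsaturated acid is the retron of an ester-enolate [3,3] shift whose oxygen was on C7. Because C4 and C7 both hang from the C3a–C7a bond, that allylic ester is a δ-lactone fused to ring B.

Two corrections to the usual description of this step:
- The lactone ring (C7, O, C=O, C4, C3a, C7a) and ring A are both six-membered. The step exchanges one ring for the other and contracts nothing.
- C4 of the lactone becomes trigonal in the ketene acetal. Only the C7 configuration and the E geometry of C5=C6 carry stereochemical information into the product.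

## Logic of the disconnections

**26 ⇒ 23 (through 25 and 24).** The C4–C5 bond is cut and an O–C7 bond is drawn in its place, the reverse of a [3,3] shift. This is the only cut that removes both quaternary carbons, ring A and the C6=C7 alkene at once and leaves the acid free. What remains is a bicyclic lactone with a single quaternary carbinol carbon. The forward step must join two fully substituted carbons through a boat, and 23 must carry the dienyl group on C7 cis to H-7a and an E C5=C6 alkene.

**23 ⇒ 21 (through 22).** The acyl C–O bond of the ring and the C7–ethyl bond are cut. C7 is then a ketone carbon, and its configuration becomes a question of which face a nucleophile attacks. The ethyl group is made the nucleophile and the dienyl group the ketone substituent, because a Felkin–Anh analysis predicts the needed C7 epimer for that ordering and the wrong one for the reverse. The forward step needs clean 1,2-addition to an enolisable dienone and ring closure under base, since the tertiary dienylic alcohol would ionise in acid.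

**21 ⇒ 12 + 18 (through 20 and 19).** The C6–C7 bond is cut between an aldehyde carbon and an alkenyl nucleophile, with one oxidation-level adjustment. This splits the molecule into a ring-B aldehyde and a stereodefined diene. The forward step must retain both alkene geometries and react at the aldehyde in the presence of the ester.

**18 ⇒ 16 ⇒ 14 ⇒ 13.** The C5–ethyl and C6–halogen bonds are cut across a terminal alkyne, so a syn addition fixes the trisubstituted alkene geometry by mechanism. The alkyne comes from one-carbon homologation of 13. The forward carbometalation must place the metal on the terminal carbon.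

**12 ⇒ 11 ⇒ 10 ⇒ 9.** The aldehyde is masked as a dithioacetal and the C3–ethyl bond is cut back to a ketone through an enol triflate. This returns ring B to a cyclopentanone with all three stereocentres in place. The forward steps need enolisation toward C2 only and a coupling that tolerates sulfur and an ester.

**9 ⇒ 3 + 6 (as 7) + 5.** The C7–C7a and C3a–C4 bonds are cut: conjugate addition of a one-carbon acyl anion equivalent, then alkylation of the resulting enolate. The single stereocentre of 3 relays to C7a and then C3a, and 5 brings C4 with it. The forward step needs 1,4-addition and C-alkylation by a secondary electrophile before the enolate equilibrates.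

**3 ⇒ 1 and 5 ⇒ 4.** Dehydrogenation on the side remote from the methyl group and O-sulfonylation. Both start from commercial single enantiomers.

## Other disconnections considered

**Alternative 1:** The cut is at C7–C7a and C3a–C4, the two exocyclic bonds of ring B. In the forward step the lithiated 2-ethyl dithiane A1 adds to 3 anti to the methyl group, and the enolate displaces triflate from 5 anti to the new substituent, giving keto ester A2.
- In its favour: three contiguous stereocentres from one, in one flask, by polar chemistry at low temperature. A2 already carries the C7 ethyl group.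
- Against it here: it closes no ring and makes neither quaternary carbon, so the C4–C5 problem is untouched. The stereocentre it sets at C4 is erased later. Its trap is a secondary, base-sensitive triflate.
- Comparison on structure: it addresses ring B only. The chosen plan uses the same tactic in step 3 (with 7 in place of A1), so on ring B the two are equal.
- Comparison on mechanism: it is stepwise and ionic, and easier to predict than a crowded pericyclic boat. On that point it is the better.
- Comparison on step economy: A2 would reach 23 two steps sooner than 9 does, which is also better. That holds only if an alkenyl nucleophile attacks the ethyl ketone on the face opposite to the Felkin–Anh prediction.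
- As a key step it can only precede step 13. It cannot replace it.

**Alternative 2:** The cut is at C6=C7. In the forward step tetraene A3 (two vinyl groups on C5, a but-1-en-2-yl group on C7a, plus the ring-B alkene) undergoes ring-closing metathesis between the 1,1-disubstituted alkene and one vinyl group, giving A4. A cross-metathesis on the remaining vinyl group would then give A5, and ester cleavage would give 26.
- In its favour: closure to a six-membered trisubstituted cycloalkene is dependable, neutral and near room temperature. The key step forms no bond between quaternary carbons and needs no tertiary allylic ester.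
- Against it here: A3 must already contain the C4–C5 bond and the C4 stereocentre, so the hardest bond is only moved upstream. C5 becomes stereogenic through a small conformational preference between two vinyl groups. A vinyl group on a quaternary carbon is a reluctant cross-metathesis partner. The hindered ester must be cleaved at the end.
- Comparison on structure: it closes ring A only. The chosen plan closes ring A and makes C4–C5 with both stereocentres.
- Comparison on mechanism: metal-carbene cycloaddition and cycloreversion under conformational control, against a concerted shift under geometric control.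
- Comparison on step economy: at least two steps after the key step against none.
- The mildness and functional-group tolerance of the ring closure itself are better than those of the heated rearrangement. The ring-size outcome is equal.

**Alternative 3:** The cut is at C5–C6. In the forward step the (Z)-alkenyl iodide of A6 adds to zerovalent palladium, the alkenylpalladium inserts the tethered trisubstituted alkene in 6-exo fashion, and β-hydride elimination toward the benzylic CH2 gives A5.
- In its favour: intramolecular Heck closure is an established route to quaternary carbons. After insertion the only β-hydrogens are benzylic, so the (E)-styrene must form. The step is catalytic.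
- Against it here: the C5 configuration depends on which alkene face inserts next to quaternary C4. Insertion into so hindered an alkene competes with reduction. A6 needs a geometrically pure iodoalkene and a separately controlled C4 stereocentre. An ester cleavage follows.
- Comparison on structure: it sets C5 and ring A only. The chosen plan sets C4 and C5 together.
- Comparison on mechanism: syn-insertion and syn-elimination on palladium, against a thermal pericyclic shift.
- Comparison on step economy: longer before the key step and one step more after it.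
- Revealing the styrene in the ring-closing event, so that no diene is carried through the route, is better than the chosen plan. Avoiding a tertiary dienylic ester is also better. Delivering ring A with C6=C7 in place is equal.

Key step: step 13

Assumption: the ethyl nucleophile is taken to attack ketone 21 in the Felkin–Anh sense, with the C3a arm as the large group. The reverse order of introduction is held as the fallback.

## Route

Step 1
Reactants: 1 (R)-3-methylcyclopentanone
Product: 3 (4S)-4-methylcyclopent-2-en-1-one, via silyl enol ether 2 (not isolated)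
Conditions: LiN(i-Pr)2, THF, −78 °C; Me3SiCl; then Pd(OAc)2 (10 mol%), O2, DMSO, rt
Reagents that add atoms: none
Why: Kinetic deprotonation should favour the CH2 remote from the methyl group, and Saegusa–Ito oxidation of 2 (divalent palladium enolate, β-hydride elimination) places the double bond there without touching the stereocentre. The regioisomeric enol ether can only give achiral 3-methylcyclopent-2-enone, which is removed by chromatography.

Step 2
Reactants: 4 methyl (S)-lactate
Product: 5 methyl (2S)-2-{[(trifluoromethyl)sulfonyl]oxy}propanoate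
Conditions: Tf2O, 2,6-lutidine, CH2Cl2, −78 → 0 °C
Reagents that add atoms: trifluoromethanesulfonic anhydride, O=S(=O)(OS(=O)(=O)C(F)(F)F)C(F)(F)F
Why: O-Sulfonylation of a secondary alcohol with a hindered pyridine base. The stereocentre is not involved, so the S configuration is kept.

Step 3
Reactants: 6 1,3-dithiane; 3 (4S)-4-methylcyclopent-2-en-1-one; 5 methyl (2S)-2-{[(trifluoromethyl)sulfonyl]oxy}propanoate
Product: 9 methyl (2S)-2-[(1S,2R,3S)-2-(1,3-dithian-2-yl)-3-methyl-5-oxocyclopentyl]propanoate, via 2-lithio-1,3-dithiane 7 (not isolated), via lithium enolate 8 (not isolated)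
Conditions: n-BuLi, THF, −30 °C; HMPA, 3, −78 °C; then 5, −78 → −40 °C
Reagents that add atoms: none
Why: Three-component conjugate addition–enolate alkylation. With HMPA, 7 should add 1,4 and anti to the methyl group (sets C7a). Enolate 8 should then displace triflate by SN2 with inversion, anti to the new dithianyl group (sets C3a and C4); alkylation of enolates by α-triflyloxy esters with inversion is a known reaction type.

Step 4
Reactants: 9 methyl (2S)-2-[(1S,2R,3S)-2-(1,3-dithian-2-yl)-3-methyl-5-oxocyclopentyl]propanoate
Product: 10 methyl (2S)-2-[(1S,4S,5R)-5-(1,3-dithian-2-yl)-4-methyl-2-{[(trifluoromethyl)sulfonyl]oxy}cyclopent-2-en-1-yl]propanoate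
Conditions: KN(SiMe3)2, THF, −78 °C; PhNTf2, −78 → −20 °C
Reagents that add atoms: N-phenylbis(trifluoromethanesulfonimide), O=S(=O)(N(c1ccccc1)S(=O)(=O)C(F)(F)F)C(F)(F)F
Why: Kinetic enolisation at the unhindered CH2 (C2) and O-triflation should give the less substituted enol triflate. The C3a stereocentre and the tertiary ester α-hydrogen are not deprotonated at −78 °C.

Step 5
Reactants: 10 methyl (2S)-2-[(1S,4S,5R)-5-(1,3-dithian-2-yl)-4-methyl-2-{[(trifluoromethyl)sulfonyl]oxy}cyclopent-2-en-1-yl]propanoate
Product: 11 methyl (2S)-2-[(1S,4S,5R)-5-(1,3-dithian-2-yl)-2-ethyl-4-methylcyclopent-2-en-1-yl]propanoate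
Conditions: EtMgBr, Fe(acac)3 (5 mol%), THF/NMP, −30 °C
Reagents that add atoms: ethylmagnesium bromide, CC[Mg]Br
Why: Iron-catalysed Kumada-type coupling of an alkenyl triflate with an alkyl Grignard reagent is fast at −30 °C, so the hindered methyl ester and the dithiane should survive. The C2=C3 position is fixed by the triflate.

Step 6
Reactants: 11 methyl (2S)-2-[(1S,4S,5R)-5-(1,3-dithian-2-yl)-2-ethyl-4-methylcyclopent-2-en-1-yl]propanoate
Product: 12 methyl (2S)-2-[(1R,4S,5R)-2-ethyl-5-formyl-4-methylcyclopent-2-en-1-yl]propanoate
Conditions: MeI, CaCO3, MeCN/H2O (9:1), 45 °C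
Reagents that add atoms: water, O
Why: Alkylative hydrolysis of the dithioacetal (S-methylation, then water) under carbonate buffering spares the trisubstituted alkene and the ester. C7a already has its substituent trans to both neighbours, so epimerisation is not favoured.

Step 7
Reactants: 13 (E)-cinnamaldehyde
Product: 14 [(1E)-4,4-dibromobuta-1,3-dien-1-yl]benzene
Conditions: CBr4, PPh3, CH2Cl2, 0 °C
Reagents that add atoms: carbon tetrabromide, BrC(Br)(Br)Br
Why: First stage of the Corey–Fuchs homologation (dibromo-olefination of an aldehyde). The styrene geometry is not involved.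

Step 8
Reactants: 14 [(1E)-4,4-dibromobuta-1,3-dien-1-yl]benzene
Product: 16 [(1E)-but-1-en-3-yn-1-yl]benzene, via lithium acetylide 15 (not isolated)
Conditions: n-BuLi (2.1 equiv), THF, −78 °C; then H2O
Reagents that add atoms: none
Why: Second stage of the Corey–Fuchs sequence. Bromine–lithium exchange, Fritsch–Buttenberg–Wiechell rearrangement and deprotonation give 15, which is protonated on work-up.

Step 9
Reactants: 16 [(1E)-but-1-en-3-yn-1-yl]benzene
Product: 18 [(1E,3E)-3-ethyl-4-iodobuta-1,3-dien-1-yl]benzene, via dienylcopper 17 (not isolated)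
Conditions: EtMgBr, CuBr·SMe2, Et2O, −40 → −20 °C; then I2, −50 → 0 °C
Reagents that add atoms: ethylmagnesium bromide, CC[Mg]Br; iodine, II
Why: Normant carbocupration adds ethyl and copper syn across the terminal alkyne with copper on the terminal carbon, and iodinolysis of 17 proceeds with retention. Ethyl and iodine therefore end cis, and iodine trans to the styryl group.

Step 10
Reactants: 18 [(1E,3E)-3-ethyl-4-iodobuta-1,3-dien-1-yl]benzene; 12 methyl (2S)-2-[(1R,4S,5R)-2-ethyl-5-formyl-4-methylcyclopent-2-en-1-yl]propanoate
Product: 20 methyl (2S)-2-[(1R,4S,5R)-2-ethyl-5-[(2E,4E)-3-ethyl-1-hydroxy-5-phenylpenta-2,4-dien-1-yl]-4-methylcyclopent-2-en-1-yl]propanoate (both carbinol epimers), via dienyllithium 19 (not isolated)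
Conditions: t-BuLi (2 equiv), Et2O, −78 °C; then 12, −78 °C; AcOH, −78 °C
Reagents that add atoms: none
Why: Iodine–lithium exchange retains the alkene geometry, and 19 should add to the aldehyde far faster than to the hindered ester at −78 °C. The new carbinol centre is unselective and is removed in step 11; the cold acidic quench prevents the secondary alkoxide from lactonising.

Step 11
Reactants: 20 methyl (2S)-2-[(1R,4S,5R)-2-ethyl-5-[(2E,4E)-3-ethyl-1-hydroxy-5-phenylpenta-2,4-dien-1-yl]-4-methylcyclopent-2-en-1-yl]propanoate
Product: 21 methyl (2S)-2-[(1R,4S,5R)-2-ethyl-5-[(2E,4E)-3-ethyl-5-phenylpenta-2,4-dienoyl]-4-methylcyclopent-2-en-1-yl]propanoate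
Conditions: MnO2, CH2Cl2, rt
Reagents that add atoms: none
Why: MnO2 oxidises a doubly allylic secondary alcohol under neutral conditions. Both epimers of 20 converge, and the acid-sensitive dienyl carbinol is never exposed to acid.

Step 12
Reactants: 21 methyl (2S)-2-[(1R,4S,5R)-2-ethyl-5-[(2E,4E)-3-ethyl-5-phenylpenta-2,4-dienoyl]-4-methylcyclopent-2-en-1-yl]propanoate
Product: 23 (1R,4S,4aR,7S,7aR)-1,5-diethyl-1-[(1E,3E)-2-ethyl-4-phenylbuta-1,3-dien-1-yl]-4,7-dimethyl-4,4a,7,7a-tetrahydrocyclopenta[c]pyran-3(1H)-one, via hydroxy ester 22 (not isolated)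
Conditions: EtMgBr, CeCl3, THF, −78 °C; H2O; then NaH, THF, 0 °C → rt
Reagents that add atoms: ethylmagnesium bromide, CC[Mg]Br
Why: Organocerium 1,2-addition suppresses enolisation and conjugate addition. Felkin–Anh attack antiperiplanar to the more substituted C7a–C3a bond, with the small ethyl group passing the C1 side, should place the dienyl group cis to H-7a (this sets C7). The sodium alkoxide of 22 then closes the δ-lactone on the methyl ester with loss of methoxide.

Step 13
Reactants: 23 (1R,4S,4aR,7S,7aR)-1,5-diethyl-1-[(1E,3E)-2-ethyl-4-phenylbuta-1,3-dien-1-yl]-4,7-dimethyl-4,4a,7,7a-tetrahydrocyclopenta[c]pyran-3(1H)-one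
Product: 26 (1S,3aS,4S,5R,7aR)-3,5,7-triethyl-1,4-dimethyl-5-[(E)-2-phenylethenyl]-3a,4,5,7a-tetrahydro-1H-indene-4-carboxylic acid, via silyl ketene acetal 24 (not isolated), via trimethylsilyl ester 25 (not isolated)
Conditions: KN(SiMe3)2, Me3SiCl, THF/toluene, −78 °C → rt; toluene, 110 °C; then 0.5 M HCl, THF, 0 °C
Reagents that add atoms: none
Why: The base removes the axial C4 hydrogen of 23 and Me3SiCl traps the enolate as cyclic ketene acetal 24, whose C4=C(O) geometry is fixed by the ring. On heating, 24 should undergo a concerted, suprafacial [3,3] shift (Ireland–Claisen rearrangement) that forms C4–C5, breaks O–C7 and moves the alkene to C6=C7, giving 25, which mild acid hydrolyses to 26. The closest known type is the rearrangement of silyl ketene acetals of lactones bearing an alkenyl group on the carbinol carbon to cycloalkenecarboxylic acids. Ring A closes because C4 and C5 are tied by the C3a–C7a bond: the six reacting atoms and this two-carbon bridge form a bicyclo[2.2.2]octene-like array, so only a boat is possible, and the six-membered lactone is exchanged for the six-membered carbocycle. C4 is controlled by C7: the dienyl arm can reach only the face of the ketene acetal on which it is anchored, which puts the carboxyl cis to H-3a and the methyl trans. C5 is controlled by the E geometry of C5=C6: the ethyl group, cis to C7, lies inside the boat and ends trans to the carboxyl, with the styryl group cis to it. C1, C3a and C7a are spectators, so the trans fusion is carried through. There is one α-hydrogen and one allylic C–O bond, so no regiochemical choice arises; the shift must only outrun ionisation of the tertiary dienylic C–O bond, which the non-polar medium is meant to slow. The step is unimolecular and driven by C=O formation, but the crowded transition state will need the heat.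

## Compound list

1 | (R)-3-methylcyclopentanone | O=C1CC[C@@H](C)C1 | starting material
2 | trimethyl{[(4R)-4-methylcyclopent-1-en-1-yl]oxy}silane | C[Si](C)(C)OC1=CC[C@@H](C)C1 | intermediate
3 | (4S)-4-methylcyclopent-2-en-1-one | C[C@H]1CC(=O)C=C1 | intermediate
4 | methyl (S)-lactate | C[C@H](O)C(=O)OC | starting material
5 | methyl (2S)-2-{[(trifluoromethyl)sulfonyl]oxy}propanoate | C[C@H](OS(=O)(=O)C(F)(F)F)C(=O)OC | intermediate
6 | 1,3-dithiane | C1CSCSC1 | starting material
7 | 2-lithio-1,3-dithiane | [Li]C1SCCCS1 | intermediate
8 | lithium (3R,4S)-3-(1,3-dithian-2-yl)-4-methylcyclopent-1-en-1-olate | S1CCCSC1[C@@H]1[C@@H](C)CC(O[Li])=C1 | intermediate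
9 | methyl (2S)-2-[(1S,2R,3S)-2-(1,3-dithian-2-yl)-3-methyl-5-oxocyclopentyl]propanoate | S1CCCSC1[C@@H]1[C@@H](C)CC(=O)[C@H]1[C@H](C)C(=O)OC | intermediate
10 | methyl (2S)-2-[(1S,4S,5R)-5-(1,3-dithian-2-yl)-4-methyl-2-{[(trifluoromethyl)sulfonyl]oxy}cyclopent-2-en-1-yl]propanoate | S1CCCSC1[C@@H]1[C@@H](C)C=C(OS(=O)(=O)C(F)(F)F)[C@H]1[C@H](C)C(=O)OC | intermediate
11 | methyl (2S)-2-[(1S,4S,5R)-5-(1,3-dithian-2-yl)-2-ethyl-4-methylcyclopent-2-en-1-yl]propanoate | S1CCCSC1[C@@H]1[C@@H](C)C=C(CC)[C@H]1[C@H](C)C(=O)OC | intermediate
12 | methyl (2S)-2-[(1R,4S,5R)-2-ethyl-5-formyl-4-methylcyclopent-2-en-1-yl]propanoate | O=C[C@@H]1[C@@H](C)C=C(CC)[C@H]1[C@H](C)C(=O)OC | intermediate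
13 | (E)-cinnamaldehyde | O=C/C=C/c1ccccc1 | starting material
14 | [(1E)-4,4-dibromobuta-1,3-dien-1-yl]benzene | BrC(Br)=C/C=C/c1ccccc1 | intermediate
15 | [(3E)-4-phenylbut-3-en-1-yn-1-yl]lithium | [Li]C#C/C=C/c1ccccc1 | intermediate
16 | [(1E)-but-1-en-3-yn-1-yl]benzene | C#C/C=C/c1ccccc1 | intermediate
17 | [(1E,3E)-2-ethyl-4-phenylbuta-1,3-dien-1-yl]copper (as its MgBr2 complex) | [Cu]/C=C(CC)/C=C/c1ccccc1 | intermediate
18 | [(1E,3E)-3-ethyl-4-iodobuta-1,3-dien-1-yl]benzene | I/C=C(CC)/C=C/c1ccccc1 | intermediate
19 | [(1E,3E)-2-ethyl-4-phenylbuta-1,3-dien-1-yl]lithium | [Li]/C=C(CC)/C=C/c1ccccc1 | intermediate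
20 | methyl (2S)-2-[(1R,4S,5R)-2-ethyl-5-[(2E,4E)-3-ethyl-1-hydroxy-5-phenylpenta-2,4-dien-1-yl]-4-methylcyclopent-2-en-1-yl]propanoate (both carbinol epimers) | OC(/C=C(CC)/C=C/c1ccccc1)[C@@H]1[C@@H](C)C=C(CC)[C@H]1[C@H](C)C(=O)OC | intermediate
21 | methyl (2S)-2-[(1R,4S,5R)-2-ethyl-5-[(2E,4E)-3-ethyl-5-phenylpenta-2,4-dienoyl]-4-methylcyclopent-2-en-1-yl]propanoate | O=C(/C=C(CC)/C=C/c1ccccc1)[C@@H]1[C@@H](C)C=C(CC)[C@H]1[C@H](C)C(=O)OC | intermediate
22 | methyl (2S)-2-[(1R,4S,5R)-2-ethyl-5-[(3R,4E,6E)-5-ethyl-3-hydroxy-7-phenylhepta-4,6-dien-3-yl]-4-methylcyclopent-2-en-1-yl]propanoate | CC[C@](O)(/C=C(CC)/C=C/c1ccccc1)[C@@H]1[C@@H](C)C=C(CC)[C@H]1[C@H](C)C(=O)OC | intermediate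
23 | (1R,4S,4aR,7S,7aR)-1,5-diethyl-1-[(1E,3E)-2-ethyl-4-phenylbuta-1,3-dien-1-yl]-4,7-dimethyl-4,4a,7,7a-tetrahydrocyclopenta[c]pyran-3(1H)-one | CC[C@]1(OC(=O)[C@@H](C)[C@@H]2C(CC)=C[C@H](C)[C@@H]12)/C=C(CC)/C=C/c1ccccc1 | intermediate
24 | {[(1R,4aS,7S,7aR)-1,5-diethyl-1-[(1E,3E)-2-ethyl-4-phenylbuta-1,3-dien-1-yl]-4,7-dimethyl-1,4a,7,7a-tetrahydrocyclopenta[c]pyran-3-yl]oxy}(trimethyl)silane | CC[C@]1(OC(O[Si](C)(C)C)=C(C)[C@@H]2C(CC)=C[C@H](C)[C@@H]12)/C=C(CC)/C=C/c1ccccc1 | intermediate
25 | trimethylsilyl (1S,3aS,4S,5R,7aR)-3,5,7-triethyl-1,4-dimethyl-5-[(E)-2-phenylethenyl]-3a,4,5,7a-tetrahydro-1H-indene-4-carboxylate | CCC1=C[C@](/C=C/c2ccccc2)(CC)[C@@](C)(C(=O)O[Si](C)(C)C)[C@@H]2C(CC)=C[C@H](C)[C@@H]12 | intermediate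
26 | (1S,3aS,4S,5R,7aR)-3,5,7-triethyl-1,4-dimethyl-5-[(E)-2-phenylethenyl]-3a,4,5,7a-tetrahydro-1H-indene-4-carboxylic acid | CCC1=C[C@](/C=C/c2ccccc2)(CC)[C@@](C)(C(=O)O)[C@@H]2C(CC)=C[C@H](C)[C@@H]12 | target

## Step count and least certain steps

Total: 13 steps. Longest linear sequence: 9 steps (steps 1, 3, 4, 5, 6, 10, 11, 12, 13).

**Step 13 (key step).** The boat that joins two fully substituted carbons holds the C5 ethyl group against the ring fusion, so the shift may be slow. The ketene acetal could then be lost by oxygen-to-carbon silyl migration, by reversion to 23, or by heterolysis of the tertiary dienylic C–O bond followed by elimination. The fallback sets out from 23 and returns at 26. It replaces the enolate-derived ketene acetal by a neutral allyl vinyl ether that needs no enolisation and tolerates higher temperature. Reduction with i-Bu2AlH (toluene, −78 °C) should give the lactol (1R,4S,4aR,7S,7aR)-1,5-diethyl-1-[(1E,3E)-2-ethyl-4-phenylbuta-1,3-dien-1-yl]-4,7-dimethyl-1,3,4,4a,7,7a-hexahydrocyclopenta[c]pyran-3-ol F1. Dehydration (MsCl, Et3N, CH2Cl2) should give the cyclic enol ether (1R,4aS,7S,7aR)-1,5-diethyl-1-[(1E,3E)-2-ethyl-4-phenylbuta-1,3-dien-1-yl]-4,7-dimethyl-1,4a,7,7a-tetrahydrocyclopenta[c]pyran F2. Thermal Claisen rearrangement of this 2-alkenyl-3,4-dihydro-2H-pyran (xylene, 180–200 °C, sealed tube) has the same boat topology and therefore the same C4/C5 outcome, and should give the aldehyde (1S,3aS,4S,5R,7aR)-3,5,7-triethyl-1,4-dimethyl-5-[(E)-2-phenylethenyl]-3a,4,5,7a-tetrahydro-1H-indene-4-carbaldehyde F3. Pinnick oxidation (NaClO2, NaH2PO4, 2-methylbut-2-ene, t-BuOH/H2O) then gives 26.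

**Step 12.** The facial bias at the ketone is small: both ring arms next to C7a carry their substituents on the face remote from the acyl group. Coordination of the reagent to the ester could also deliver ethyl from the C3a side, so poor or reversed facial selectivity is the likely failure. Conjugate addition is a lesser risk. The fallback reverses the order of introduction; it sets out from 12 and returns at 22. EtMgBr (THF, −78 °C) gives the secondary alcohol methyl (2S)-2-[(1R,4S,5R)-2-ethyl-5-(1-hydroxypropyl)-4-methylcyclopent-2-en-1-yl]propanoate F4. Dess–Martin oxidation gives the ethyl ketone methyl (2S)-2-[(1R,4S,5R)-2-ethyl-4-methyl-5-propanoylcyclopent-2-en-1-yl]propanoate F5. Addition of 19 with CeCl3 to F5 should, under the facial preference that caused the failure, give 22, which is closed with NaH as before.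

**Step 3.** Enolate 8 may abstract the acidic α-hydrogen of 5 instead of displacing triflate, may be O-alkylated in the HMPA medium, or may equilibrate before it is trapped. The fallback uses a primary electrophile and adds the methyl group later, which is allowed because the C4 configuration is erased in 24. It sets out from 3 and 6 and returns at 11. Trapping 8 with methyl bromoacetate gives the keto ester methyl 2-[(1S,2R,3S)-2-(1,3-dithian-2-yl)-3-methyl-5-oxocyclopentyl]acetate F6. The conditions of steps 4 and 5 give the enol triflate methyl 2-[(1S,4S,5R)-5-(1,3-dithian-2-yl)-4-methyl-2-{[(trifluoromethyl)sulfonyl]oxy}cyclopent-2-en-1-yl]acetate F7 and the ester methyl 2-[(1S,4S,5R)-5-(1,3-dithian-2-yl)-2-ethyl-4-methylcyclopent-2-en-1-yl]acetate F8. Methylation of F8 (LiN(i-Pr)2, MeI, THF, −78 °C) gives 11, possibly with its C4 epimer methyl (2R)-2-[(1S,4S,5R)-5-(1,3-dithian-2-yl)-2-ethyl-4-methylcyclopent-2-en-1-yl]propanoate F9. F9 need not be removed, because both epimers converge at 24.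

## Further compounds

F1 | step 13 | (1R,4S,4aR,7S,7aR)-1,5-diethyl-1-[(1E,3E)-2-ethyl-4-phenylbuta-1,3-dien-1-yl]-4,7-dimethyl-1,3,4,4a,7,7a-hexahydrocyclopenta[c]pyran-3-ol (both anomers) | CC[C@]1(OC(O)[C@@H](C)[C@@H]2C(CC)=C[C@H](C)[C@@H]12)/C=C(CC)/C=C/c1ccccc1
F2 | step 13 | (1R,4aS,7S,7aR)-1,5-diethyl-1-[(1E,3E)-2-ethyl-4-phenylbuta-1,3-dien-1-yl]-4,7-dimethyl-1,4a,7,7a-tetrahydrocyclopenta[c]pyran | CC[C@]1(OC=C(C)[C@@H]2C(CC)=C[C@H](C)[C@@H]12)/C=C(CC)/C=C/c1ccccc1
F3 | step 13 | (1S,3aS,4S,5R,7aR)-3,5,7-triethyl-1,4-dimethyl-5-[(E)-2-phenylethenyl]-3a,4,5,7a-tetrahydro-1H-indene-4-carbaldehyde | CCC1=C[C@](/C=C/c2ccccc2)(CC)[C@@](C)(C=O)[C@@H]2C(CC)=C[C@H](C)[C@@H]12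
F4 | step 12 | methyl (2S)-2-[(1R,4S,5R)-2-ethyl-5-(1-hydroxypropyl)-4-methylcyclopent-2-en-1-yl]propanoate (both carbinol epimers) | CCC(O)[C@@H]1[C@@H](C)C=C(CC)[C@H]1[C@H](C)C(=O)OC
F5 | step 12 | methyl (2S)-2-[(1R,4S,5R)-2-ethyl-4-methyl-5-propanoylcyclopent-2-en-1-yl]propanoate | CCC(=O)[C@@H]1[C@@H](C)C=C(CC)[C@H]1[C@H](C)C(=O)OC
F6 | step 3 | methyl 2-[(1S,2R,3S)-2-(1,3-dithian-2-yl)-3-methyl-5-oxocyclopentyl]acetate | S1CCCSC1[C@@H]1[C@@H](C)CC(=O)[C@H]1CC(=O)OC
F7 | step 3 | methyl 2-[(1S,4S,5R)-5-(1,3-dithian-2-yl)-4-methyl-2-{[(trifluoromethyl)sulfonyl]oxy}cyclopent-2-en-1-yl]acetate | S1CCCSC1[C@@H]1[C@@H](C)C=C(OS(=O)(=O)C(F)(F)F)[C@H]1CC(=O)OC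
F8 | step 3 | methyl 2-[(1S,4S,5R)-5-(1,3-dithian-2-yl)-2-ethyl-4-methylcyclopent-2-en-1-yl]acetate | S1CCCSC1[C@@H]1[C@@H](C)C=C(CC)[C@H]1CC(=O)OC
F9 | step 3 | methyl (2R)-2-[(1S,4S,5R)-5-(1,3-dithian-2-yl)-2-ethyl-4-methylcyclopent-2-en-1-yl]propanoate | S1CCCSC1[C@@H]1[C@@H](C)C=C(CC)[C@H]1[C@@H](C)C(=O)OC
A1 | alternative 1 | 2-ethyl-2-lithio-1,3-dithiane | CCC1([Li])SCCCS1
A2 | alternative 1 | methyl (2S)-2-[(1S,2R,3S)-2-(2-ethyl-1,3-dithian-2-yl)-3-methyl-5-oxocyclopentyl]propanoate | CCC1(SCCCS1)[C@@H]2[C@@H](C)CC(=O)[C@H]2[C@H](C)C(=O)OC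
A3 | alternative 2 | methyl (2S)-2-[(1S,4S,5R)-5-(but-1-en-2-yl)-2-ethyl-4-methylcyclopent-2-en-1-yl]-3-ethenyl-3-ethyl-2-methylpent-4-enoate | C=C(CC)[C@@H]1[C@@H](C)C=C(CC)[C@H]1[C@](C)(C(=O)OC)C(CC)(C=C)C=C
A4 | alternative 2 | methyl (1S,3aS,4S,5R,7aR)-5-ethenyl-3,5,7-triethyl-1,4-dimethyl-3a,4,5,7a-tetrahydro-1H-indene-4-carboxylate | CCC1=C[C@](C=C)(CC)[C@@](C)(C(=O)OC)[C@@H]2C(CC)=C[C@H](C)[C@@H]12
A5 | alternative 3 | methyl (1S,3aS,4S,5R,7aR)-3,5,7-triethyl-1,4-dimethyl-5-[(E)-2-phenylethenyl]-3a,4,5,7a-tetrahydro-1H-indene-4-carboxylate | CCC1=C[C@](/C=C/c2ccccc2)(CC)[C@@](C)(C(=O)OC)[C@@H]2C(CC)=C[C@H](C)[C@@H]12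
A6 | alternative 3 | methyl (2S,3E)-2-[(1S,4S,5R)-2-ethyl-5-[(1Z)-1-iodobut-1-en-2-yl]-4-methylcyclopent-2-en-1-yl]-3-ethyl-2-methyl-5-phenylpent-3-enoate | CC/C(=C/I)[C@@H]1[C@@H](C)C=C(CC)[C@H]1[C@](C)(C(=O)OC)/C(CC)=C/Cc1ccccc1
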